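The runs were computed on assumed constants, noise included.

The last reading of the west run, at 59 h, stood at 0.2386 M of Pdt. You now have to decide whether the same charge, left standing until 180 h as the north-west run, will do, or whether it needs the extra Ctl of the south run.

| setting | west | north | south | north-west |
|---|---|---|---|---|
| Sbt | 0.300 M | 0.600 M | 0.300 M | 0.300 M |
| Ctl | 0.00600 M | 0.00600 M | 0.00900 M | 0.00600 M |
| time |  |  |  | 180 h |

- west run (time / h: [Pdt] / M): 2.1: 0.0246; 6.4: 0.0665; 12: 0.1059; 19: 0.1466; 28: 0.1794; 37: 0.2060; 48: 0.2217; 59: 0.2386
- north run (time / h: [Pdt] / M): 2.1: 0.0402; 6.4: 0.1085; 12: 0.1784; 19: 0.2455; 28: 0.3062; 37: 0.3606; 48: 0.4100; 59: 0.4474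
- south run (time / h: [Pdt] / M): 2.1: 0.0319; 6.4: 0.0794; 12: 0.1278; 19: 0.1679; 28: 0.2004; 37: 0.2238; 48: 0.2488; 59: 0.2582

(scatter of a reading: 0.002 M)

1. how the opening rate goes with [Ctl] round the charge of the west run: the exponent of the rate at two percent of Sbt gone to Pdt
2. how the opening rate goes with [Sbt] round the charge of the west run: the exponent of the rate at two percent of Sbt gone to Pdt (one fixed amount of Pdt, the same in the runs compared)
3. Pdt in the north-west run at 180 h, as a share of the Sbt charged

- Overall: Sbt -> Pdt, with Ctl as catalyst.
- Constant volume, constant temperature.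
- Readings of a species count what is bound in complexes too.
- An order is taken over about fifteen percent of the charge, up and down.

Work with the fraction of Sbt left, one minus Pdt over the Sbt charged, and not with the Pdt made. In the west run it is 40.2% at 28 h, 26.1% at 48 h and 20.5% at 59 h. Between the first and last of these, the fall reads 0.0218 h⁻¹. Call this the late loss constant, the natural logarithm of the fall in the fraction left, per hour: a pseudo-first-order constant read from the tail.

The opening stretch won't serve, because the first reading of the west run gives 0.0407 h⁻¹, about twice the late value. The tail, however, holds steady: the two parts of it read 0.0216 h⁻¹ and 0.0220 h⁻¹, with no sign of a stop.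

A steady constant multiplies the fraction left by one factor, here 7.17% over the remaining 121 h. So I reckon 1.47% left in the north-west run, which is 98.5% made. That 1.47% is what extra Ctl could still win in this reckoning. The tail of the south run won't take the same reckoning, since its two parts read 0.0333 h⁻¹ and 0.0184 h⁻¹. I would charge the west recipe unchanged and wait.

The forecast gave 0.58 for the Ctl order, 0.72 for the Sbt order and 94% made, a yield below mine, with the caution “A reversible limit could lower this”.

The flask gives 0.55, 0.72 and 98.4%, so 1.60% is left against my 1.47%.

    Ctl + Sbt ⇌ Ctl.Sbt (84.96 M⁻¹ h⁻¹, 17.71 h⁻¹)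
    Ctl.Sbt → Pdt + Ctl (2.059 h⁻¹)
    Ctl.Sbt → Q + Sbt (0.1256 h⁻¹)
    Sbt → Pdt (0.01908 h⁻¹)

The north-west run reaches 98.4% because Sbt also turns to Pdt directly, without the catalyst. The same run with that step taken away makes 32.8% of Pdt at 180 h, leaving 67.2% of its Sbt. From the last west reading to 180 h in the north-west run, which has the same charge, the fraction left falls at 0.0211 h⁻¹, against the late loss constant of 0.0218 h⁻¹.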